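**Plan**

- Feature used: in ring A the segment C3(OH)–C2(H)–C1(OMe)–C6 is a 1,3-dioxygenated four-carbon unit (an oxygenated diene), and C4/C5, which carry a benzyl group and the CH2CH2 bridge to ring B, are the two carbons of an alkyne; the C4 benzyl is carried as an aroyl group so that it activates the alkyne.
- Retrosynthetic cuts, in order: the four O–benzyl bonds; the C4 benzylic C=O (deoxygenation); ring A bonds C3–C4 and C5–C6 ([4+2]); the carbinol–alkyne bond of the ynone; the alkyne carbon, the bridge and the diarylmethane bond of ring B; the γ-C–CH2Ar bond of the acetoacetate-derived diene.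
- Forward: the ring B arm is built from 3-bromo-5-hydroxybenzaldehyde up to ynone 11 (steps 1–7), the diene 19 from methyl acetoacetate (steps 8–10); ring A is the only ring formed and closes in step 11; deoxygenation and debenzylation finish (steps 12–13).
- Stereochemistry: the target is achiral with no stereocentre; the only geometric requirement is the C3=C4 geometry of diene 19, with the arylmethyl group pointing outward.

Key step: step 11

Remark: 4-(benzyloxy)phenylmagnesium bromide (3) and LiN(iPr)2 are taken as commercial THF solutions; carbinols 4, 10 and 23 are racemic and cycloadduct 20 is a diastereomer mixture, and all of these sp3 centres are removed within the route.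

**Route**

Step 1
Reactants: 1 3-bromo-5-hydroxybenzaldehyde
Product: 2 3-(benzyloxy)-5-bromobenzaldehyde
Conditions: BnBr, K2CO3, DMF, rt
Reagents that add atoms: benzyl bromide, BrCc1ccccc1
Why: Williamson etherification of the phenoxide with a reactive benzylic bromide; aldehyde and aryl bromide are inert to K2CO3 in DMF.

Step 2
Reactants: 2 3-(benzyloxy)-5-bromobenzaldehyde; 3 4-(benzyloxy)phenylmagnesium bromide
Product: 4 [3-(benzyloxy)-5-bromophenyl][4-(benzyloxy)phenyl]methanol
Conditions: 3 (1.2 equiv), THF, 0 °C; then sat. aq. NH4Cl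
Reagents that add atoms: none
Why: Grignard 1,2-addition to an aromatic aldehyde; the aryl bromide does not exchange with an aryl Grignard reagent at 0 °C, and the racemic carbinol centre is removed in step 3.

Step 3
Reactants: 4 [3-(benzyloxy)-5-bromophenyl][4-(benzyloxy)phenyl]methanol
Product: 5 1-(benzyloxy)-3-[4-(benzyloxy)benzyl]-5-bromobenzene
Conditions: Et3SiH, CF3CO2H, CH2Cl2, 0 °C
Reagents that add atoms: none
Why: Ionic hydrogenation: acid ionises the doubly benzylic alcohol to a cation stabilised by the para-benzyloxyphenyl ring, which the silane reduces faster than aryl benzyl ethers are cleaved at 0 °C.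

Step 4
Reactants: 5 1-(benzyloxy)-3-[4-(benzyloxy)benzyl]-5-bromobenzene
Product: 6 3-{3-(benzyloxy)-5-[4-(benzyloxy)benzyl]phenyl}propanal
Conditions: allyl alcohol, Pd(OAc)2 (5 mol %), Bu4NCl, NaHCO3, DMF, 90 °C
Reagents that add atoms: allyl alcohol, C=CCO
Why: Heck arylation of allyl alcohol under ligand-free phase-transfer conditions; after insertion at the terminal carbon, β-hydride elimination toward the carbinol carbon gives an enol that tautomerises to the saturated aldehyde.

Step 5
Reactants: 6 3-{3-(benzyloxy)-5-[4-(benzyloxy)benzyl]phenyl}propanal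
Product: 7 1-(benzyloxy)-3-[4-(benzyloxy)benzyl]-5-(but-3-yn-1-yl)benzene
Conditions: dimethyl (1-diazo-2-oxopropyl)phosphonate, K2CO3, MeOH, 0 °C to rt
Reagents that add atoms: Ohira–Bestmann reagent, COP(=O)(OC)C(=[N+]=[N-])C(C)=O
Why: Seyferth–Gilbert homologation in the Ohira–Bestmann variant, whose mild carbonate/methanol conditions convert enolisable aliphatic aldehydes into terminal alkynes without aldol loss.

Step 6
Reactants: 7 1-(benzyloxy)-3-[4-(benzyloxy)benzyl]-5-(but-3-yn-1-yl)benzene; 8 4-(benzyloxy)benzaldehyde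
Product: 10 1-[4-(benzyloxy)phenyl]-5-{3-(benzyloxy)-5-[4-(benzyloxy)benzyl]phenyl}pent-2-yn-1-ol, via lithium acetylide 9 (not isolated)
Conditions: n-BuLi, THF, −78 °C; then 8, −78 to 0 °C; then sat. aq. NH4Cl
Reagents that add atoms: none
Why: Acetylide addition to an aldehyde; the terminal alkyne C–H is far more acidic than the diarylmethane CH2, so n-BuLi metalates it selectively at −78 °C, and the racemic carbinol centre is removed in step 7.

Step 7
Reactants: 10 1-[4-(benzyloxy)phenyl]-5-{3-(benzyloxy)-5-[4-(benzyloxy)benzyl]phenyl}pent-2-yn-1-ol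
Product: 11 1-[4-(benzyloxy)phenyl]-5-{3-(benzyloxy)-5-[4-(benzyloxy)benzyl]phenyl}pent-2-yn-1-one
Conditions: MnO2 (activated, excess), CH2Cl2, rt
Reagents that add atoms: none
Why: MnO2 oxidation of an alcohol that is both propargylic and benzylic; the neutral conditions avoid isomerising the ynone to an allenyl ketone.

Step 8
Reactants: 12 methyl acetoacetate; 13 4-(benzyloxy)benzyl chloride
Product: 15 methyl 5-[4-(benzyloxy)phenyl]-3-oxopentanoate, via acetoacetate dianion 14 (not isolated)
Conditions: NaH, THF, 0 °C; n-BuLi, 0 °C; then 13, 0 °C to rt; then 1 M HCl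
Reagents that add atoms: none
Why: γ-Alkylation of the acetoacetate dianion, whose terminal carbanion is the more nucleophilic site and reacts with one equivalent of a benzylic chloride.

Step 9
Reactants: 15 methyl 5-[4-(benzyloxy)phenyl]-3-oxopentanoate
Product: 17 methyl (2E)-5-[4-(benzyloxy)phenyl]-3-methoxypent-2-enoate, via dimethyl ketal 16 (not isolated)
Conditions: HC(OMe)3, H2SO4 (cat.), MeOH, rt to 50 °C
Reagents that add atoms: trimethyl orthoformate, COC(OC)OC; methanol (solvent, exchanges methoxy groups with the orthoester), CO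
Why: Acid-catalysed ketalisation of the ketone followed by elimination of methanol into conjugation with the ester (enol ether formation from a β-keto ester), which should give the thermodynamically preferred E-β-methoxy enoate.

Step 10
Reactants: 17 methyl (2E)-5-[4-(benzyloxy)phenyl]-3-methoxypent-2-enoate
Product: 19 (1Z,3Z)-5-[4-(benzyloxy)phenyl]-1,3-dimethoxy-1-(trimethylsilyloxy)penta-1,3-diene, via lithium dienolate 18 (not isolated)
Conditions: LiN(iPr)2, THF, −78 °C; then Me3SiCl, −78 to 0 °C; pentane, filtration, used crude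
Reagents that add atoms: chlorotrimethylsilane, C[Si](C)(C)Cl
Why: Kinetic γ-deprotonation of the β-methoxy enoate to the extended dienolate and O-silylation (vinylogous silyl ketene acetal formation); the arylmethyl group should settle cis to the small methoxy group (3Z, outward), while the C1=C2 geometry has no consequence.

Step 11
Reactants: 19 (1Z,3Z)-5-[4-(benzyloxy)phenyl]-1,3-dimethoxy-1-(trimethylsilyloxy)penta-1,3-diene; 11 1-[4-(benzyloxy)phenyl]-5-{3-(benzyloxy)-5-[4-(benzyloxy)benzyl]phenyl}pent-2-yn-1-one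
Product: 22 [4-(benzyloxy)phenyl]{3-[4-(benzyloxy)benzyl]-2-(2-{3-(benzyloxy)-5-[4-(benzyloxy)benzyl]phenyl}ethyl)-6-hydroxy-4-methoxyphenyl}methanone, via cyclohexa-1,4-diene cycloadduct 20 (not isolated), via aryl trimethylsilyl ether 21 (not isolated)
Conditions: 19 (2.5 equiv), toluene, 110 °C, sealed tube; then 1 M HCl, THF, rt
Reagents that add atoms: none
Why: The electron-rich diene 19 adds across the C≡C bond of 11 in a thermal normal-electron-demand Diels–Alder reaction that is probably asynchronous, its C4 terminus bonding first to the ynone β-carbon and the ketene acetal carbon C1 then closing onto the α-carbon; cycloadduct 20 loses methanol by 1,4-elimination and the resulting silyl ether 21 is cleaved by dilute acid. The closest known reaction type is the cycloaddition–aromatisation of 1,3-dialkoxy-1-silyloxybutadienes with acetylenic ketones and esters to give resorcinol monoethers. Ring A closes by intermolecular [4+2] cycloaddition, and both new ring bonds (C5–C6 and C3–C4 in ring A numbering) arise in this one operation. No stereocentre is kept, since the two sp3 carbons of 20 become aromatic. The step needs head-to-tail regioselectivity and reaction at C≡C in preference to C=O: the first follows from the large HOMO coefficient at diene C4 meeting the large LUMO coefficient at the ynone β-carbon, which places OH beside the aroyl carbon and OMe beside the benzyl-bearing carbon, and the second from the Lewis-acid-free thermal conditions, under which a ketone carbonyl is a poor heterodienophile.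

Step 12
Reactants: 22 [4-(benzyloxy)phenyl]{3-[4-(benzyloxy)benzyl]-2-(2-{3-(benzyloxy)-5-[4-(benzyloxy)benzyl]phenyl}ethyl)-6-hydroxy-4-methoxyphenyl}methanone
Product: 24 2-[4-(benzyloxy)benzyl]-3-(2-{3-(benzyloxy)-5-[4-(benzyloxy)benzyl]phenyl}ethyl)-4-[4-(benzyloxy)benzyl]-5-methoxyphenol, via benzhydrol 23 (not isolated)
Conditions: Et3SiH (excess), CF3CO2H, CH2Cl2, 0 °C to rt
Reagents that add atoms: none
Why: Ionic hydrogenation of a diaryl ketone: hydride transfer to the protonated carbonyl gives benzhydrol 23, which ionises to a cation stabilised by the para-benzyloxyphenyl and ortho-hydroxyaryl rings and is reduced again to the methylene.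

Step 13
Reactants: 24 2-[4-(benzyloxy)benzyl]-3-(2-{3-(benzyloxy)-5-[4-(benzyloxy)benzyl]phenyl}ethyl)-4-[4-(benzyloxy)benzyl]-5-methoxyphenol
Product: 25 2,4-bis(4-hydroxybenzyl)-3-{2-[3-hydroxy-5-(4-hydroxybenzyl)phenyl]ethyl}-5-methoxyphenol (CNP0204120.0)
Conditions: H2 (1 atm), Pd/C (10%), EtOAc–MeOH, rt
Reagents that add atoms: none
Why: Catalytic hydrogenolysis of the four aryl benzyl ethers; the diarylmethane C–C bonds and the aryl methyl ether are inert under these conditions.

**Compound list**

1 | 3-bromo-5-hydroxybenzaldehyde | O=Cc1cc(O)cc(Br)c1 | starting material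
2 | 3-(benzyloxy)-5-bromobenzaldehyde | O=Cc1cc(OCc2ccccc2)cc(Br)c1 | intermediate
3 | 4-(benzyloxy)phenylmagnesium bromide | Br[Mg]c1ccc(OCc2ccccc2)cc1 | starting material
4 | [3-(benzyloxy)-5-bromophenyl][4-(benzyloxy)phenyl]methanol (racemic) | OC(c1ccc(OCc2ccccc2)cc1)c1cc(OCc2ccccc2)cc(Br)c1 | intermediate
5 | 1-(benzyloxy)-3-[4-(benzyloxy)benzyl]-5-bromobenzene | Brc1cc(OCc2ccccc2)cc(Cc2ccc(OCc3ccccc3)cc2)c1 | intermediate
6 | 3-{3-(benzyloxy)-5-[4-(benzyloxy)benzyl]phenyl}propanal | O=CCCc1cc(OCc2ccccc2)cc(Cc2ccc(OCc3ccccc3)cc2)c1 | intermediate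
7 | 1-(benzyloxy)-3-[4-(benzyloxy)benzyl]-5-(but-3-yn-1-yl)benzene | C#CCCc1cc(OCc2ccccc2)cc(Cc2ccc(OCc3ccccc3)cc2)c1 | intermediate
8 | 4-(benzyloxy)benzaldehyde | O=Cc1ccc(OCc2ccccc2)cc1 | starting material
9 | lithium acetylide of 7 | [Li]C#CCCc1cc(OCc2ccccc2)cc(Cc2ccc(OCc3ccccc3)cc2)c1 | intermediate
10 | 1-[4-(benzyloxy)phenyl]-5-{3-(benzyloxy)-5-[4-(benzyloxy)benzyl]phenyl}pent-2-yn-1-ol (racemic) | OC(C#CCCc1cc(OCc2ccccc2)cc(Cc2ccc(OCc3ccccc3)cc2)c1)c1ccc(OCc2ccccc2)cc1 | intermediate
11 | 1-[4-(benzyloxy)phenyl]-5-{3-(benzyloxy)-5-[4-(benzyloxy)benzyl]phenyl}pent-2-yn-1-one | O=C(C#CCCc1cc(OCc2ccccc2)cc(Cc2ccc(OCc3ccccc3)cc2)c1)c1ccc(OCc2ccccc2)cc1 | intermediate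
12 | methyl acetoacetate | COC(=O)CC(C)=O | starting material
13 | 4-(benzyloxy)benzyl chloride | ClCc1ccc(OCc2ccccc2)cc1 | starting material
14 | methyl acetoacetate dianion (sodium lithium salt) | [Na+].[Li+].COC(=O)[CH-]C(=O)[CH2-] | intermediate
15 | methyl 5-[4-(benzyloxy)phenyl]-3-oxopentanoate | COC(=O)CC(=O)CCc1ccc(OCc2ccccc2)cc1 | intermediate
16 | methyl 5-[4-(benzyloxy)phenyl]-3,3-dimethoxypentanoate | COC(=O)CC(OC)(OC)CCc1ccc(OCc2ccccc2)cc1 | intermediate
17 | methyl (2E)-5-[4-(benzyloxy)phenyl]-3-methoxypent-2-enoate | COC(=O)/C=C(/OC)CCc1ccc(OCc2ccccc2)cc1 | intermediate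
18 | lithium dienolate of 17 | [Li+].CO/C([O-])=C/C(OC)=C/Cc1ccc(OCc2ccccc2)cc1 | intermediate
19 | (1Z,3Z)-5-[4-(benzyloxy)phenyl]-1,3-dimethoxy-1-(trimethylsilyloxy)penta-1,3-diene | CO/C(O[Si](C)(C)C)=C/C(OC)=C/Cc1ccc(OCc2ccccc2)cc1 | intermediate
20 | [4-(benzyloxy)phenyl]{3-[4-(benzyloxy)benzyl]-2-(2-{3-(benzyloxy)-5-[4-(benzyloxy)benzyl]phenyl}ethyl)-4,6-dimethoxy-6-(trimethylsilyloxy)cyclohexa-1,4-dien-1-yl}methanone (diastereomer mixture, both sp3 centres lost on aromatisation) | COC1(O[Si](C)(C)C)C=C(OC)C(Cc2ccc(OCc3ccccc3)cc2)C(CCc2cc(OCc3ccccc3)cc(Cc3ccc(OCc4ccccc4)cc3)c2)=C1C(=O)c1ccc(OCc2ccccc2)cc1 | intermediate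
21 | trimethylsilyl ether of 22 | COc1cc(O[Si](C)(C)C)c(C(=O)c2ccc(OCc3ccccc3)cc2)c(CCc2cc(OCc3ccccc3)cc(Cc3ccc(OCc4ccccc4)cc3)c2)c1Cc1ccc(OCc2ccccc2)cc1 | intermediate
22 | [4-(benzyloxy)phenyl]{3-[4-(benzyloxy)benzyl]-2-(2-{3-(benzyloxy)-5-[4-(benzyloxy)benzyl]phenyl}ethyl)-6-hydroxy-4-methoxyphenyl}methanone | COc1cc(O)c(C(=O)c2ccc(OCc3ccccc3)cc2)c(CCc2cc(OCc3ccccc3)cc(Cc3ccc(OCc4ccccc4)cc3)c2)c1Cc1ccc(OCc2ccccc2)cc1 | intermediate
23 | 3-[4-(benzyloxy)benzyl]-2-{[4-(benzyloxy)phenyl](hydroxy)methyl}... i.e. the benzhydrol from reduction of the C=O of 22 (racemic) | COc1cc(O)c(C(O)c2ccc(OCc3ccccc3)cc2)c(CCc2cc(OCc3ccccc3)cc(Cc3ccc(OCc4ccccc4)cc3)c2)c1Cc1ccc(OCc2ccccc2)cc1 | intermediate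
24 | 2-[4-(benzyloxy)benzyl]-3-(2-{3-(benzyloxy)-5-[4-(benzyloxy)benzyl]phenyl}ethyl)-4-[4-(benzyloxy)benzyl]-5-methoxyphenol | COc1cc(O)c(Cc2ccc(OCc3ccccc3)cc2)c(CCc2cc(OCc3ccccc3)cc(Cc3ccc(OCc4ccccc4)cc3)c2)c1Cc1ccc(OCc2ccccc2)cc1 | intermediate
25 | 2,4-bis(4-hydroxybenzyl)-3-{2-[3-hydroxy-5-(4-hydroxybenzyl)phenyl]ethyl}-5-methoxyphenol | COc1cc(O)c(Cc2ccc(O)cc2)c(CCc2cc(O)cc(Cc3ccc(O)cc3)c2)c1Cc1ccc(O)cc1 | target

**Summary**

Total step count: 13. Longest linear sequence: 10 steps (steps 1–7, then 11–13); the diene arm (steps 8–10) joins at step 11.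

Steps most likely to fail:

Step 11. Bond formation between the substituted diene terminus and the alkyl-bearing alkyne carbon may be slower than thermal or hydrolytic loss of the diene. The acceptor is only a donor-substituted aryl ketone, so the ynone could be recovered while 19 reverts to 17. Loss of silanol in place of methanol would give some dimethyl ether. The fallback sets out from alkyne 7 and moves the aryl group to a later stage so that a smaller and more electrophilic dienophile is used. Lithiation of 7 with n-BuLi and formylation with DMF should give 5-{3-(benzyloxy)-5-[4-(benzyloxy)benzyl]phenyl}pent-2-ynal F1. Cycloaddition of F1 with diene 19 in toluene at 60–80 °C and dilute acid work-up should give 3-[4-(benzyloxy)benzyl]-2-(2-{3-(benzyloxy)-5-[4-(benzyloxy)benzyl]phenyl}ethyl)-6-hydroxy-4-methoxybenzaldehyde F2, with the same regiochemistry. Addition of Grignard reagent 3 (over two equivalents, the first consumed by the phenol) to F2 gives benzhydrol 23, where the detour comes back to the route; the conditions of step 12 then carry 23 to 24.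

Step 10. γ-Deprotonation of the β-methoxy enoate may compete with addition of the amide to the enoate. The silyl ketene acetal may hydrolyse back to 17 on handling. Part of the material may form as the 3,4-isomer with the arylmethyl group inward, which cannot reach the reactive s-cis geometry. The fallback sets out from β-keto ester 15 and uses the bis(silyloxy) diene class, made by two-stage silylation. Me3SiCl/Et3N should give methyl (2Z)-5-[4-(benzyloxy)phenyl]-3-(trimethylsilyloxy)pent-2-enoate F3. LiN(iPr)2 then Me3SiCl at −78 °C should give (1Z,3Z)-5-[4-(benzyloxy)phenyl]-1-methoxy-1,3-bis(trimethylsilyloxy)penta-1,3-diene F4. Cycloaddition of F4 with ynone 11 and acid work-up should give [4-(benzyloxy)phenyl]{3-[4-(benzyloxy)benzyl]-2-(2-{3-(benzyloxy)-5-[4-(benzyloxy)benzyl]phenyl}ethyl)-4,6-dihydroxyphenyl}methanone F5. Methylation of F5 with one equivalent of MeI and K2CO3 in acetone should take place at the hydroxyl para to the ketone, since the ortho hydroxyl is held in a hydrogen bond to the carbonyl. This returns to the route at 22.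

Step 12. Hydride delivery to the twisted, doubly ortho-substituted and hydrogen-bonded carbonyl may be slow. Prolonged acid exposure could then cleave benzyl ethers or let the benzhydryl cation alkylate a neighbouring electron-rich ring. The fallback sets out from 22 and separates the two reductions. LiAlH4 in THF at 0 °C should give benzhydrol 23, isolated here. Hydrogenation of 23 over Pd/C in EtOAc–AcOH should cleave the four benzyl ethers and the doubly benzylic C–O bond in one operation, returning to the route at target 25. This detour makes no compound beyond the list, entry F0.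

**Further compounds**

F1 | step 11 | 5-{3-(benzyloxy)-5-[4-(benzyloxy)benzyl]phenyl}pent-2-ynal | O=CC#CCCc1cc(OCc2ccccc2)cc(Cc2ccc(OCc3ccccc3)cc2)c1
F2 | step 11 | 3-[4-(benzyloxy)benzyl]-2-(2-{3-(benzyloxy)-5-[4-(benzyloxy)benzyl]phenyl}ethyl)-6-hydroxy-4-methoxybenzaldehyde | COc1cc(O)c(C=O)c(CCc2cc(OCc3ccccc3)cc(Cc3ccc(OCc4ccccc4)cc3)c2)c1Cc1ccc(OCc2ccccc2)cc1
F3 | step 10 | methyl (2Z)-5-[4-(benzyloxy)phenyl]-3-(trimethylsilyloxy)pent-2-enoate | COC(=O)/C=C(\O[Si](C)(C)C)CCc1ccc(OCc2ccccc2)cc1
F4 | step 10 | (1Z,3Z)-5-[4-(benzyloxy)phenyl]-1-methoxy-1,3-bis(trimethylsilyloxy)penta-1,3-diene | CO/C(O[Si](C)(C)C)=C/C(O[Si](C)(C)C)=C/Cc1ccc(OCc2ccccc2)cc1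
F5 | step 10 | [4-(benzyloxy)phenyl]{3-[4-(benzyloxy)benzyl]-2-(2-{3-(benzyloxy)-5-[4-(benzyloxy)benzyl]phenyl}ethyl)-4,6-dihydroxyphenyl}methanone | Oc1cc(O)c(C(=O)c2ccc(OCc3ccccc3)cc2)c(CCc2cc(OCc3ccccc3)cc(Cc3ccc(OCc4ccccc4)cc3)c2)c1Cc1ccc(OCc2ccccc2)cc1
F0 | step 12 | none | none
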